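Retrosynthesis (carotenoid numbering: C1 = CMe2, C3 = CHOH, C4=C5, C6 = ring CH, chain from C7): cut C7=C8 (Julia–Kocienski; ring sulfone plus C20 dialdehyde), then the ring bond C1–C6 together with C7–S in one event, then C4=C5 and C4–C5 (dehydration, aldol) back to mesityl oxide and methyl vinyl ketone.
Enabling feature: ring carbons C1–C2–C3(O)–C4=C5–C6 are the six carbons of a 3-oxidohexa-1,3,5-triene; with C3 as a ketone, the gem-dimethyl carbon C1 is an enone β-carbon, C6 is the γ-carbon of the same ketone, and the exocyclic C7 is a 1,6-acceptor terminus where a thiol can switch the trienolate on and leave the olefination handle.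
Forward: acyclic trienone (E/Z mixture) → thiol-triggered 6π ring closure gives the only ring, with quaternary C1, the C4=C5 alkene, the C3 ketone and sulfur on C7 → C3 reduction, silylation, S-oxidation → the C20 chain is joined last, then desilylation.
Stereochemistry: C6 (R) from the chiral catalyst in the electrocyclization; C3 (S) from reagent-controlled Corey–Bakshi–Shibata reduction; chain geometry from the all-E dialdehyde and the E-selective olefination.

Key step: step 3

Assumption: all-E crocetin dialdehyde 13 (the C20 dialdehyde of carotenoid chemistry) is taken as a purchasable building block.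

Step 1
Reactants: 1 mesityl oxide (4-methylpent-3-en-2-one); 2 methyl vinyl ketone (but-3-en-2-one)
Product: 4 (±)-6-hydroxy-2,6-dimethylocta-2,7-dien-4-one, via lithium dienolate 3 (not isolated)
Conditions: LiN(i-Pr)2 (1.05 equiv), THF, −78 °C; then 2, −78 °C; AcOH in THF at −78 °C
Reagents that add atoms: none
Why: Kinetic deprotonation of the enone at its α'-methyl group gives the cross-conjugated lithium dienolate, whose aldol (1,2-) addition to the ketone of 2 at −78 °C should be faster than Michael addition, and the cold acidic quench prevents retro-aldol; the tertiary carbinol centre is formed racemic and is removed in step 2.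

Step 2
Reactants: 4 (±)-6-hydroxy-2,6-dimethylocta-2,7-dien-4-one
Product: 6 2,6-dimethylocta-2,5,7-trien-4-one (ocimenone; 5E/5Z mixture), via tertiary mesylate 5 (not isolated)
Conditions: MeSO2Cl, Et3N, CH2Cl2, 0 °C; then DBU, 0 °C → rt
Reagents that add atoms: none
Why: Sulfonylation of the β-hydroxyl followed by E1cB elimination through the ketone enolate should give the conjugated trienone, and both isomers of the new trisubstituted alkene are acceptable because step 3 is stereoconvergent.

Step 3
Reactants: 6 2,6-dimethylocta-2,5,7-trien-4-one (5E/5Z mixture)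
Product: 8 (4R)-3,5,5-trimethyl-4-{[(1-phenyl-1H-tetrazol-5-yl)sulfanyl]methyl}cyclohex-2-en-1-one, via trienolate 7 (not isolated)
Conditions: 1-phenyl-1H-tetrazole-5-thiol (1.0 equiv), chiral iminophosphorane–thiourea organocatalyst ArNHC(S)NH–CH(t-Bu)–CH2–N=P(C6H4-4-OMe)3, Ar = 3,5-(CF3)2C6H3 (10 mol %; the enantiomer that leads to 4R), toluene, 0 → 40 °C
Reagents that add atoms: 1-phenyl-1H-tetrazole-5-thiol, Sc1nnnn1-c1ccccc1
Why: Proposed new method: the catalyst-bound thiolate adds reversibly to the terminal vinyl carbon C7 of 6 (1,6-thia-Michael addition), which creates regiospecifically the 3-oxidohexa-1,3,5-triene 7 (C1=C2–C3(O−)=C4–C5=C6), and this closes by an oxyanion-accelerated thermal 6π electrocyclization that forms the C1–C6 bond and the quaternary C1 before C2-protonation releases the conjugated enone 8. The closest known reaction types are the base-mediated closure of phorone to isophorone and the low-temperature electrocyclization of 3-oxidohexatrienes on the one hand, and bifunctional Brønsted base/hydrogen-bond-donor catalysis of enantioselective sulfa-Michael additions and of enolate-type Nazarov electrocyclizations on the other. The cyclohexene ring closes in the 6π-disrotatory mode, formally a 6-endo vinylogous Michael addition of C6 to the β,β-dimethyl enone carbon C1. The only new stereocentre, C6, is set by the catalyst: thiourea and protonated iminophosphorane hold O3 of the trienolate so that one helical sense of the s-cis,s-cis triene should be preferred and C1 bonds to one face of C6, whose CH2S group points outward, while C1 carries two methyl groups and is not stereogenic. Because sulfur addition is reversible and the open adducts re-enolize, both alkene isomers of 6 and all enolate geometries should drain through the single trienolate geometry that can reach the helical transition state (a stereoconvergent funnel). The step needs regioselectivity for C6 over the methyl carbons on C5 and C1, secured in the substrate by the unsubstituted C7 terminus as the only unhindered acceptor position, so that the only enolate formed is the C3–C6 dienolate; it also needs S- rather than N-attack, expected from the soft sulfur under kinetic conditions, and a product that keeps its configuration, expected because the hindered γ-C–H at C6 of 8 is removed far more slowly than the α-C–H of the open adduct.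

Step 4
Reactants: 8 (4R)-3,5,5-trimethyl-4-{[(1-phenyl-1H-tetrazol-5-yl)sulfanyl]methyl}cyclohex-2-en-1-one
Product: 9 (1S,4R)-3,5,5-trimethyl-4-{[(1-phenyl-1H-tetrazol-5-yl)sulfanyl]methyl}cyclohex-2-en-1-ol
Conditions: (R)-2-methyl-CBS-oxazaborolidine (20 mol %), catecholborane (1.5 equiv), toluene, −78 °C; aqueous NaOH work-up
Reagents that add atoms: none
Why: Corey–Bakshi–Shibata reduction, in which the oxazaborolidine binds the carbonyl with the alkenyl flank as the larger group and delivers hydride to one face under reagent control (by analogy with the (R)-catalyst giving (S)-1-phenylethanol), should set C3 as S, cis to the C6 substituent, and catecholborane at −78 °C ensures 1,2-reduction.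

Step 5
Reactants: 9 (1S,4R)-3,5,5-trimethyl-4-{[(1-phenyl-1H-tetrazol-5-yl)sulfanyl]methyl}cyclohex-2-en-1-ol
Product: 10 5-({[(1R,4S)-4-{[tert-butyl(dimethyl)silyl]oxy}-2,6,6-trimethylcyclohex-2-en-1-yl]methyl}sulfanyl)-1-phenyl-1H-tetrazole
Conditions: TBSCl, imidazole, DMF, rt
Reagents that add atoms: tert-butyldimethylsilyl chloride (TBSCl), CC(C)(C)[Si](C)(C)Cl
Why: Imidazole-promoted silylation of the secondary allylic alcohol masks the hydroxyl against the base of step 7 and against aryl migration from sulfur to oxygen at the sulfone stage, and touches no stereocentre.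

Step 6
Reactants: 10 5-({[(1R,4S)-4-{[tert-butyl(dimethyl)silyl]oxy}-2,6,6-trimethylcyclohex-2-en-1-yl]methyl}sulfanyl)-1-phenyl-1H-tetrazole
Product: 12 5-({[(1R,4S)-4-{[tert-butyl(dimethyl)silyl]oxy}-2,6,6-trimethylcyclohex-2-en-1-yl]methyl}sulfonyl)-1-phenyl-1H-tetrazole, via sulfoxide 11 (not isolated)
Conditions: (NH4)6Mo7O24·4H2O (10 mol %), 30 % aqueous H2O2 (excess), EtOH, 0 °C → rt
Reagents that add atoms: hydrogen peroxide, OO
Why: Molybdate-catalysed peroxide oxidation takes the sulfide through the sulfoxide to the sulfone, the peroxomolybdate attacking sulfur much faster than the hindered trisubstituted alkene, while silyl ether and stereocentres are untouched.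

Step 7
Reactants: 12 5-({[(1R,4S)-4-{[tert-butyl(dimethyl)silyl]oxy}-2,6,6-trimethylcyclohex-2-en-1-yl]methyl}sulfonyl)-1-phenyl-1H-tetrazole; 13 all-E crocetin dialdehyde
Product: 15 (3S,6R)-3-{[tert-butyl(dimethyl)silyl]oxy}-8'-apo-ε-caroten-8'-al, via potassium sulfonyl carbanion 14 (not isolated)
Conditions: KN(SiMe3)2 (1.0 equiv), THF/DME, −78 °C; cannulated into 13 (3 equiv), −78 → 0 °C; exclusion of light
Reagents that add atoms: none
Why: Julia–Kocienski olefination, in which the α-sulfonyl carbanion adds to one aldehyde group of the excess dialdehyde and Smiles rearrangement with loss of SO2 and tetrazololate gives the C7=C8 alkene, should be E-selective for a β-branched alkyl tetrazolyl sulfone with a potassium counter-ion, and the stoichiometric premetalation leaves the doubly allylic C6–H untouched.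

Step 8
Reactants: 15 (3S,6R)-3-{[tert-butyl(dimethyl)silyl]oxy}-8'-apo-ε-caroten-8'-al
Product: 16 (3S,6R)-3-hydroxy-8'-apo-ε-caroten-8'-al
Conditions: Bu4NF, AcOH (1:1), THF, 0 °C → rt, dark
Reagents that add atoms: none
Why: Fluoride-induced desilylation, buffered with acetic acid so that the polyenal and the doubly allylic C6–H meet no free base and the acid-labile allylic C3–OH is not ionized, should free the target with both stereocentres and the all-E chain unchanged.

Compound list
1 | mesityl oxide (4-methylpent-3-en-2-one) | CC(C)=CC(C)=O | starting material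
2 | methyl vinyl ketone (but-3-en-2-one) | CC(=O)C=C | starting material
3 | lithium 4-methylpenta-1,3-dien-2-olate (not isolated) | [Li+].[O-]C(=C)C=C(C)C | intermediate
4 | (±)-6-hydroxy-2,6-dimethylocta-2,7-dien-4-one | CC(C)=CC(=O)CC(C)(O)C=C | intermediate
5 | (±)-3,7-dimethyl-5-oxoocta-1,6-dien-3-yl methanesulfonate (not isolated) | CC(C)=CC(=O)CC(C)(OS(C)(=O)=O)C=C | intermediate
6 | 2,6-dimethylocta-2,5,7-trien-4-one (ocimenone; 5E/5Z mixture, alkene geometry left open) | CC(C)=CC(=O)C=C(C)C=C | intermediate
7 | (4E,6E)-2,6-dimethyl-8-[(1-phenyl-1H-tetrazol-5-yl)sulfanyl]octa-2,4,6-trien-4-olate (3-oxidohexatriene, reactive geometry, ion pair with the protonated catalyst; not isolated) | CC(C)=C/C([O-])=C\C(C)=C\CSc1nnnn1-c1ccccc1 | intermediate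
8 | (4R)-3,5,5-trimethyl-4-{[(1-phenyl-1H-tetrazol-5-yl)sulfanyl]methyl}cyclohex-2-en-1-one | CC1=CC(=O)CC(C)(C)[C@H]1CSc1nnnn1-c1ccccc1 | intermediate
9 | (1S,4R)-3,5,5-trimethyl-4-{[(1-phenyl-1H-tetrazol-5-yl)sulfanyl]methyl}cyclohex-2-en-1-ol | CC1=C[C@@H](O)CC(C)(C)[C@H]1CSc1nnnn1-c1ccccc1 | intermediate
10 | 5-({[(1R,4S)-4-{[tert-butyl(dimethyl)silyl]oxy}-2,6,6-trimethylcyclohex-2-en-1-yl]methyl}sulfanyl)-1-phenyl-1H-tetrazole | CC1=C[C@@H](O[Si](C)(C)C(C)(C)C)CC(C)(C)[C@H]1CSc1nnnn1-c1ccccc1 | intermediate
11 | 5-({[(1R,4S)-4-{[tert-butyl(dimethyl)silyl]oxy}-2,6,6-trimethylcyclohex-2-en-1-yl]methyl}sulfinyl)-1-phenyl-1H-tetrazole (both configurations at sulfur; not isolated) | CC1=C[C@@H](O[Si](C)(C)C(C)(C)C)CC(C)(C)[C@H]1CS(=O)c1nnnn1-c1ccccc1 | intermediate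
12 | 5-({[(1R,4S)-4-{[tert-butyl(dimethyl)silyl]oxy}-2,6,6-trimethylcyclohex-2-en-1-yl]methyl}sulfonyl)-1-phenyl-1H-tetrazole | CC1=C[C@@H](O[Si](C)(C)C(C)(C)C)CC(C)(C)[C@H]1CS(=O)(=O)c1nnnn1-c1ccccc1 | intermediate
13 | all-E crocetin dialdehyde ((2E,4E,6E,8E,10E,12E,14E)-2,6,11,15-tetramethylhexadeca-2,4,6,8,10,12,14-heptaenedial) | O=C/C(C)=C/C=C/C(C)=C/C=C/C=C(C)/C=C/C=C(\C)C=O | starting material
14 | potassium salt of the α-sulfonyl carbanion of 12 (not isolated) | [K+].CC1=C[C@@H](O[Si](C)(C)C(C)(C)C)CC(C)(C)[C@H]1[CH-]S(=O)(=O)c1nnnn1-c1ccccc1 | intermediate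
15 | (3S,6R)-3-{[tert-butyl(dimethyl)silyl]oxy}-8'-apo-ε-caroten-8'-al | CC1=C[C@@H](O[Si](C)(C)C(C)(C)C)CC(C)(C)[C@H]1/C=C/C(C)=C/C=C/C(C)=C/C=C/C=C(C)/C=C/C=C(\C)C=O | intermediate
16 | (3S,6R)-3-hydroxy-8'-apo-ε-caroten-8'-al | CC1=C[C@@H](O)CC(C)(C)[C@H]1/C=C/C(C)=C/C=C/C(C)=C/C=C/C=C(C)/C=C/C=C(\C)C=O | target

Total step count: 8. Longest linear sequence: 8 steps (1 → 16).

Steps most likely to fail

Step 3 (proposed new method).
- Risks: C-protonation of the trienolate may outrun ring closure, so that material rests at the open 1,6-adduct. The ambident thiolate may add through nitrogen on warming. A catalyst bound at O3, 1,3 to both termini, may give poor facial control. Slow base-mediated loss and re-addition of thiolate at C7 may erode the configuration at C6.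
- Fallback (known chemistry only), from 1 back to the route at 10: mesityl oxide 1 is annulated with ethyl acetoacetate (ZnCl2, heat, removal of water; Michael addition then aldol condensation) to racemic ethyl 2,6,6-trimethyl-4-oxocyclohex-2-ene-1-carboxylate F1. Reduction with (R)-2-methyl-CBS-oxazaborolidine and catecholborane should give the 4S alcohols of both C1 epimers, from which the cis isomer ethyl (1R,4S)-4-hydroxy-2,6,6-trimethylcyclohex-2-ene-1-carboxylate F2 is separated by chromatography; the trans isomer is reoxidized with MnO2 and recycled. Silylation (TBSCl, imidazole) gives ethyl (1R,4S)-4-{[tert-butyl(dimethyl)silyl]oxy}-2,6,6-trimethylcyclohex-2-ene-1-carboxylate F3. LiAlH4 reduces the ester to [(1R,4S)-4-{[tert-butyl(dimethyl)silyl]oxy}-2,6,6-trimethylcyclohex-2-en-1-yl]methanol F4. Mitsunobu thioetherification with 1-phenyl-1H-tetrazole-5-thiol (PPh3, diisopropyl azodicarboxylate) then gives 10.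

Step 4.
- Risks: reagent control may be incomplete because the two flanks of the carbonyl (the CH2 next to quaternary C1 and the β,β-disubstituted alkene) are of similar size. The axial methyl group on C1 may steer hydride toward the trans alcohol. Borane binding to the tetrazole may slow catalyst turnover.
- Fallback, from 8 back to the route at 9: reduction of 8 with LiBH(s-Bu)3 (THF, −78 °C) under substrate control, with hydride expected to enter anti to the axial C1 methyl group, should give the trans alcohol (1R,4R)-3,5,5-trimethyl-4-{[(1-phenyl-1H-tetrazol-5-yl)sulfanyl]methyl}cyclohex-2-en-1-ol F5. Mitsunobu inversion with 4-nitrobenzoic acid (PPh3, diisopropyl azodicarboxylate) gives (1S,4R)-3,5,5-trimethyl-4-{[(1-phenyl-1H-tetrazol-5-yl)sulfanyl]methyl}cyclohex-2-en-1-yl 4-nitrobenzoate F6. Methanolysis (K2CO3, MeOH) gives 9.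

Step 7.
- Risks: the hindered carbanion may add slowly and decay by self-condensation. The product may be olefinated a second time at the distal aldehyde. Base may attack the unprotected polyenal, and the kinetic E preference may be incomplete.
- Fallback, from 13 (with carbanion 14) back to the route at 15: 13 is treated with one equivalent of 2,2-dimethylpropane-1,3-diol (pyridinium p-toluenesulfonate, toluene) and the mono-acetal, crocetin dialdehyde mono(2,2-dimethylpropane-1,3-diyl acetal) F7, is separated from dialdehyde and bis-acetal. Carbanion 14 is added to one equivalent of F7 to give (3S,6R)-3-{[tert-butyl(dimethyl)silyl]oxy}-8'-apo-ε-caroten-8'-al 2,2-dimethylpropane-1,3-diyl acetal F8. Mild hydrolysis (pyridinium p-toluenesulfonate, acetone–water) frees 15.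

Further compounds
F1 | step 3 | (±)-ethyl 2,6,6-trimethyl-4-oxocyclohex-2-ene-1-carboxylate | CCOC(=O)C1C(C)=CC(=O)CC1(C)C
F2 | step 3 | ethyl (1R,4S)-4-hydroxy-2,6,6-trimethylcyclohex-2-ene-1-carboxylate | CC1=C[C@@H](O)CC(C)(C)[C@H]1C(=O)OCC
F3 | step 3 | ethyl (1R,4S)-4-{[tert-butyl(dimethyl)silyl]oxy}-2,6,6-trimethylcyclohex-2-ene-1-carboxylate | CC1=C[C@@H](O[Si](C)(C)C(C)(C)C)CC(C)(C)[C@H]1C(=O)OCC
F4 | step 3 | [(1R,4S)-4-{[tert-butyl(dimethyl)silyl]oxy}-2,6,6-trimethylcyclohex-2-en-1-yl]methanol | CC1=C[C@@H](O[Si](C)(C)C(C)(C)C)CC(C)(C)[C@H]1CO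
F5 | step 4 | (1R,4R)-3,5,5-trimethyl-4-{[(1-phenyl-1H-tetrazol-5-yl)sulfanyl]methyl}cyclohex-2-en-1-ol | CC1=C[C@H](O)CC(C)(C)[C@H]1CSc1nnnn1-c1ccccc1
F6 | step 4 | (1S,4R)-3,5,5-trimethyl-4-{[(1-phenyl-1H-tetrazol-5-yl)sulfanyl]methyl}cyclohex-2-en-1-yl 4-nitrobenzoate | CC1=C[C@@H](OC(=O)c2ccc(cc2)[N+](=O)[O-])CC(C)(C)[C@H]1CSc1nnnn1-c1ccccc1
F7 | step 7 | crocetin dialdehyde mono(2,2-dimethylpropane-1,3-diyl acetal) | O=C/C(C)=C/C=C/C(C)=C/C=C/C=C(C)/C=C/C=C(\C)C1OCC(C)(C)CO1
F8 | step 7 | (3S,6R)-3-{[tert-butyl(dimethyl)silyl]oxy}-8'-apo-ε-caroten-8'-al 2,2-dimethylpropane-1,3-diyl acetal | CC1=C[C@@H](O[Si](C)(C)C(C)(C)C)CC(C)(C)[C@H]1/C=C/C(C)=C/C=C/C(C)=C/C=C/C=C(C)/C=C/C=C(\C)C1OCC(C)(C)CO1
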